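Ring A is a hexasubstituted benzene in which oxygens (ring A carbons 2, 4 and 6) alternate with carbon substituents (butanoyl on carbon 1, methyl on carbon 3, the bridging CH2 on carbon 5). It is cut into a four-carbon vinylketene (carbons 2, 1, 6 and 5) and a two-carbon silyl ynol ether (carbons 3 and 4). One thermal cascade of a cyclobutenone with 1-(triisopropylsiloxy)propyne forms the ring A bonds 2–3, 4–5 and 1–2 and closes the ring with five substituents in place; only carbon 1 stays open for the butanoyl group. The precursor is a cyclobut-2-en-1-one carrying the protected ring B benzyl group on position 2 and a triisopropylsiloxy group on position 3.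

Key step: step 12

Numbering and assumption: ring A carbons are counted from the butanoyl-bearing carbon (1) through OH (2), methyl (3), OH (4) and the bridge CH2 (5) to OH (6). Ring B carbons are counted from the bridge-bearing carbon (1) through OH (2), propanoyl (3), OH (4) and methyl (5) to OMe (6). The target is achiral. Ethoxyethyne (hexane solution) and prop-1-yne (THF solution) are taken as purchasable; ketene is made by pyrolysis of acetone and passed directly into the reaction.

Design remark: an alkyl ether on ring A carbon 6 could only be cleaved with reagents that also attack the doubly flanked methyl ether on ring B carbon 6. The 3-ethoxycyclobutenone is therefore converted into its triisopropylsilyl analogue before the annulation. The ring B ketone rules out an organolithium for the benzyl–alkyne bond, which is made with an alkynylzinc chloride instead.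

Step 1
Reactants: 1 2-methylbenzene-1,3,5-triol; 2 propanoyl chloride
Product: 3 1-(2,4,6-trihydroxy-3-methylphenyl)propan-1-one
Conditions: AlCl3 (3.5 equiv), PhNO2–CH2Cl2, 0 → 45 °C; aq. HCl
Reagents that add atoms: none
Why: Friedel–Crafts acylation of the phloroglucinol nucleus, in which the two free ring carbons are equivalent and the first acyl group deactivates the ring towards a second one, so a single C-acyl product is expected.

Step 2
Reactants: 3 1-(2,4,6-trihydroxy-3-methylphenyl)propan-1-one
Product: 4 1-(2,6-dihydroxy-4-methoxy-3-methylphenyl)propan-1-one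
Conditions: Me2SO4 (1.05 equiv), K2CO3 (1.1 equiv), acetone, rt → 40 °C
Reagents that add atoms: dimethyl sulfate, COS(=O)(=O)OC
Why: Williamson O-methylation, in which the hydroxyl para to the ketone is the most acidic and is not held in a hydrogen bond to the carbonyl, so one equivalent of base and electrophile should methylate it ahead of the two chelated ortho hydroxyls.

Step 3
Reactants: 4 1-(2,6-dihydroxy-4-methoxy-3-methylphenyl)propan-1-one
Product: 5 2,4-dihydroxy-6-methoxy-5-methyl-3-propanoylbenzaldehyde
Conditions: Cl2CHOMe (1.3 equiv), TiCl4 (3 equiv), CH2Cl2, −10 → 0 °C; then 1 M HCl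
Reagents that add atoms: dichloromethyl methyl ether, COC(Cl)Cl; water, O
Why: Rieche formylation at the only free ring carbon (ring B carbon 1), which lies ortho to a phenol oxygen bound to TiCl4, while the enolisable ketone side chain is left alone (a Vilsmeier reagent could attack it) and aqueous hydrolysis of the aryl(chloro)methyl ether releases the aldehyde.

Step 4
Reactants: 5 2,4-dihydroxy-6-methoxy-5-methyl-3-propanoylbenzaldehyde
Product: 6 2,4-bis(benzyloxy)-6-methoxy-5-methyl-3-propanoylbenzaldehyde
Conditions: BnBr (2.6 equiv), K2CO3 (3 equiv), Bu4NI (cat.), DMF, 60 °C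
Reagents that add atoms: benzyl bromide, BrCc1ccccc1
Why: Williamson etherification of both carbonyl-chelated phenols, which needs a polar solvent and warming but has no competing site because every ring carbon is substituted and K2CO3 is too weak to enolise the ketone.

Step 5
Reactants: 6 2,4-bis(benzyloxy)-6-methoxy-5-methyl-3-propanoylbenzaldehyde
Product: 7 1-[2,6-bis(benzyloxy)-3-(hydroxymethyl)-4-methoxy-5-methylphenyl]propan-1-one
Conditions: NaBH4 (1 equiv), MeOH–THF, −20 → 0 °C
Reagents that add atoms: none
Why: Chemoselective borohydride reduction, in which the aldehyde should react far faster than the ethyl ketone that is twisted out of conjugation and shielded by two ortho benzyloxy groups.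

Step 6
Reactants: 7 1-[2,6-bis(benzyloxy)-3-(hydroxymethyl)-4-methoxy-5-methylphenyl]propan-1-one
Product: 8 1-[2,6-bis(benzyloxy)-3-(bromomethyl)-4-methoxy-5-methylphenyl]propan-1-one
Conditions: CBr4 (1.3 equiv), PPh3 (1.3 equiv), CH2Cl2, 0 °C; used at once
Reagents that add atoms: carbon tetrabromide, BrC(Br)(Br)Br
Why: Appel bromination under neutral conditions, suited to an electron-rich benzylic alcohol whose bromide ionises easily but cannot self-alkylate because the ring has no free position.

Step 7
Reactants: 8 1-[2,6-bis(benzyloxy)-3-(bromomethyl)-4-methoxy-5-methylphenyl]propan-1-one; 9 ethoxyethyne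
Product: 12 1-[2,6-bis(benzyloxy)-3-(3-ethoxyprop-2-yn-1-yl)-4-methoxy-5-methylphenyl]propan-1-one, via lithium ethoxyacetylide 10 (not isolated), via (ethoxyethynyl)zinc chloride 11 (not isolated)
Conditions: 9, n-BuLi, THF, −78 °C; ZnCl2, −78 → 0 °C; then 8, PdCl2(DPEphos) (3 mol%), THF, rt (DPEphos = bis(2-diphenylphosphinophenyl) ether)
Reagents that add atoms: none
Why: Negishi coupling of a benzylic bromide with an alkynylzinc chloride, in which the zinc reagent tolerates the aryl ketone that a lithium acetylide would enolise or attack and the wide-bite-angle diphosphine favours the benzyl–alkynyl reductive elimination.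

Step 8
Reactants: 12 1-[2,6-bis(benzyloxy)-3-(3-ethoxyprop-2-yn-1-yl)-4-methoxy-5-methylphenyl]propan-1-one; 13 acetone
Product: 15 3-ethoxy-2-{[2,4-bis(benzyloxy)-6-methoxy-5-methyl-3-propanoylphenyl]methyl}cyclobut-2-en-1-one, via ketene 14 (not isolated)
Conditions: ketene 14 (gas, from pyrolysis of 13 at about 700 °C, passed in to excess), CH2Cl2, 0 °C → rt
Reagents that add atoms: none
Why: Ketene–ynol ether [2+2] cycloaddition under neutral, acid-free conditions, in which the ketene carbonyl carbon bonds to the nucleophilic benzyl-bearing alkyne carbon, so the arylmethyl group ends on position 2 and the ethoxy group on position 3 of the cyclobutenone.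

Step 9
Reactants: 15 3-ethoxy-2-{[2,4-bis(benzyloxy)-6-methoxy-5-methyl-3-propanoylphenyl]methyl}cyclobut-2-en-1-one
Product: 16 3-hydroxy-2-{[2,4-bis(benzyloxy)-6-methoxy-5-methyl-3-propanoylphenyl]methyl}cyclobut-2-en-1-one
Conditions: 1 M HCl, THF, 0 °C → rt
Reagents that add atoms: water, O
Why: Acid hydrolysis of the vinylogous ester (addition of water at position 3 and loss of ethanol) to the enol of a symmetrical cyclobutane-1,3-dione, which removes the ethyl group at the one stage where that is easy.

Step 10
Reactants: 16 3-hydroxy-2-{[2,4-bis(benzyloxy)-6-methoxy-5-methyl-3-propanoylphenyl]methyl}cyclobut-2-en-1-one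
Product: 17 2-{[2,4-bis(benzyloxy)-6-methoxy-5-methyl-3-propanoylphenyl]methyl}-3-(triisopropylsiloxy)cyclobut-2-en-1-one
Conditions: i-Pr3SiCl (1.1 equiv), Et3N (1.5 equiv), DMAP (cat.), CH2Cl2, 0 °C → rt
Reagents that add atoms: chlorotriisopropylsilane, CC(C)[Si](Cl)(C(C)C)C(C)C
Why: O-silylation of a vinylogous acid, whose two oxygens are equivalent so that one silyl enol ether results, with a silyl chloride mild enough to leave the hindered ketone untouched and bulky enough to give a vinylogous silyl ester that can be handled.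

Step 11
Reactants: 18 prop-1-yne
Product: 21 1-(triisopropylsiloxy)prop-1-yne, via prop-1-ynyllithium 19 (not isolated), via lithium prop-1-ynolate 20 (not isolated)
Conditions: n-BuLi, THF, −78 °C; t-BuOOLi (from t-BuOOH, LiN(SiMe3)2), −78 → 0 °C; i-Pr3SiOTf, −78 → 0 °C
Reagents that add atoms: tert-butyl hydroperoxide, CC(C)(C)OO; triisopropylsilyl trifluoromethanesulfonate, CC(C)[Si](OS(=O)(=O)C(F)(F)F)(C(C)C)C(C)C
Why: Oxidation of a lithium acetylide by lithium tert-butyl peroxide gives the ynolate, and the hard, bulky silyl triflate traps it on oxygen to give the siloxyalkyne (ynolate O-silylation).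

Step 12
Reactants: 17 2-{[2,4-bis(benzyloxy)-6-methoxy-5-methyl-3-propanoylphenyl]methyl}-3-(triisopropylsiloxy)cyclobut-2-en-1-one; 21 1-(triisopropylsiloxy)prop-1-yne
Product: 26 1-[2,6-bis(benzyloxy)-3-{[4-hydroxy-3-methyl-2,6-bis(triisopropylsiloxy)phenyl]methyl}-4-methoxy-5-methylphenyl]propan-1-one, via siloxyvinylketene 22 (not isolated), via vinylcyclobutenone 23 (not isolated), via dienylketene 24 (not isolated), via cyclohexadienone 25 (not isolated)
Conditions: 21 (2 equiv), toluene, 80 → 110 °C
Reagents that add atoms: none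
Why: Heating opens cyclobutenone 17 by a four-electron electrocyclic reaction to vinylketene 22, whose ketene C=C adds to the electron-rich alkyne 21 in a [2+2] cycloaddition to give 23; a second four-electron opening gives dienylketene 24, which closes by a six-electron electrocyclisation to dienone 25 and tautomerises to phenol 26. The closest known reaction type is the Danheiser benzannulation of cyclobutenones, 3-alkoxy members included, with siloxyalkynes, and the 3-siloxy group here is a spectator of the same electronic type. Ring A is the only ring closed, and it closes by the thermally allowed disrotatory 6π electrocyclisation that joins ring A carbons 1 and 2, after the [2+2] step has joined carbons 2 and 3 and carbons 4 and 5. No stereocentre is created, since the quaternary carbon of 23 is transient and ends as aromatic carbon 5 of ring A. The step needs regiocontrol in the [2+2] addition, and the oxygen of 21 secures it by making the methyl-bearing carbon the nucleophile that attacks the electrophilic ketene carbon (the future carbon 2), so the methyl group ends on carbon 3 and the siloxy carbon becomes carbon 4 beside the bridge. An excess of 21 should keep the cycloaddition faster than acylation of the product phenol by 22.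

Step 13
Reactants: 26 1-[2,6-bis(benzyloxy)-3-{[4-hydroxy-3-methyl-2,6-bis(triisopropylsiloxy)phenyl]methyl}-4-methoxy-5-methylphenyl]propan-1-one; 27 butanoyl chloride
Product: 28 1-[5-{[2,4-bis(benzyloxy)-6-methoxy-5-methyl-3-propanoylphenyl]methyl}-2-hydroxy-3-methyl-4,6-bis(triisopropylsiloxy)phenyl]butan-1-one
Conditions: TiCl4 (2.2 equiv), 27 (1.3 equiv), CH2Cl2, −78 → −20 °C; aq. NH4Cl
Reagents that add atoms: none
Why: Friedel–Crafts ortho-acylation directed by the TiCl4-bound phenol oxygen on ring A carbon 2, which should be fast at low temperature because ring A carbon 1 is the only unsubstituted ring carbon of the molecule and is activated by three oxygens, so the benzyl ethers of ring B should not yet be attacked by the Lewis acid.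

Step 14
Reactants: 28 1-[5-{[2,4-bis(benzyloxy)-6-methoxy-5-methyl-3-propanoylphenyl]methyl}-2-hydroxy-3-methyl-4,6-bis(triisopropylsiloxy)phenyl]butan-1-one
Product: 29 1-[3-{[2,4-bis(benzyloxy)-6-methoxy-5-methyl-3-propanoylphenyl]methyl}-2,4,6-trihydroxy-5-methylphenyl]butan-1-one
Conditions: Bu4NF (2.5 equiv), AcOH (2.5 equiv), THF, 0 °C → rt
Reagents that add atoms: none
Why: Fluoride cleavage of both aryl silyl ethers, buffered with acetic acid so that the methylene-bridged bis-acylphenol is not exposed to strong base, while benzyl and methyl ethers are inert.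

Step 15
Reactants: 29 1-[3-{[2,4-bis(benzyloxy)-6-methoxy-5-methyl-3-propanoylphenyl]methyl}-2,4,6-trihydroxy-5-methylphenyl]butan-1-one
Product: 30 1-[3-[(2,4-dihydroxy-6-methoxy-5-methyl-3-propanoylphenyl)methyl]-2,4,6-trihydroxy-5-methylphenyl]butan-1-one
Conditions: H2 (1 atm), Pd/C (10 wt% Pd), EtOAc–MeOH, rt
Reagents that add atoms: none
Why: Catalytic hydrogenolysis of the two benzyl aryl ethers, which should leave the hydrogen-bonded aryl ketones, the diarylmethane and the methyl ether on ring B carbon 6 intact and release the target under neutral conditions.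

Compound list
1 | 2-methylbenzene-1,3,5-triol | Cc1c(O)cc(O)cc1O | starting material
2 | propanoyl chloride | CCC(=O)Cl | starting material
3 | 1-(2,4,6-trihydroxy-3-methylphenyl)propan-1-one | CCC(=O)c1c(O)cc(O)c(C)c1O | intermediate
4 | 1-(2,6-dihydroxy-4-methoxy-3-methylphenyl)propan-1-one | CCC(=O)c1c(O)cc(OC)c(C)c1O | intermediate
5 | 2,4-dihydroxy-6-methoxy-5-methyl-3-propanoylbenzaldehyde | CCC(=O)c1c(O)c(C=O)c(OC)c(C)c1O | intermediate
6 | 2,4-bis(benzyloxy)-6-methoxy-5-methyl-3-propanoylbenzaldehyde | CCC(=O)c1c(OCc2ccccc2)c(C=O)c(OC)c(C)c1OCc1ccccc1 | intermediate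
7 | 1-[2,6-bis(benzyloxy)-3-(hydroxymethyl)-4-methoxy-5-methylphenyl]propan-1-one | CCC(=O)c1c(OCc2ccccc2)c(CO)c(OC)c(C)c1OCc1ccccc1 | intermediate
8 | 1-[2,6-bis(benzyloxy)-3-(bromomethyl)-4-methoxy-5-methylphenyl]propan-1-one | CCC(=O)c1c(OCc2ccccc2)c(CBr)c(OC)c(C)c1OCc1ccccc1 | intermediate
9 | ethoxyethyne | C#COCC | starting material
10 | lithium ethoxyacetylide | [Li]C#COCC | intermediate (not isolated)
11 | (ethoxyethynyl)zinc chloride | CCOC#C[Zn]Cl | intermediate (not isolated)
12 | 1-[2,6-bis(benzyloxy)-3-(3-ethoxyprop-2-yn-1-yl)-4-methoxy-5-methylphenyl]propan-1-one | CCOC#CCc1c(OCc2ccccc2)c(C(=O)CC)c(OCc2ccccc2)c(C)c1OC | intermediate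
13 | acetone | CC(C)=O | starting material
14 | ketene (ethenone) | C=C=O | intermediate (not isolated)
15 | 3-ethoxy-2-{[2,4-bis(benzyloxy)-6-methoxy-5-methyl-3-propanoylphenyl]methyl}cyclobut-2-en-1-one | CCOC1=C(Cc2c(OCc3ccccc3)c(C(=O)CC)c(OCc3ccccc3)c(C)c2OC)C(=O)C1 | intermediate
16 | 3-hydroxy-2-{[2,4-bis(benzyloxy)-6-methoxy-5-methyl-3-propanoylphenyl]methyl}cyclobut-2-en-1-one (enol of the cyclobutane-1,3-dione) | OC1=C(Cc2c(OCc3ccccc3)c(C(=O)CC)c(OCc3ccccc3)c(C)c2OC)C(=O)C1 | intermediate
17 | 2-{[2,4-bis(benzyloxy)-6-methoxy-5-methyl-3-propanoylphenyl]methyl}-3-(triisopropylsiloxy)cyclobut-2-en-1-one | CC(C)[Si](C(C)C)(C(C)C)OC1=C(Cc2c(OCc3ccccc3)c(C(=O)CC)c(OCc3ccccc3)c(C)c2OC)C(=O)C1 | intermediate (precursor of the key step)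
18 | prop-1-yne | CC#C | starting material
19 | prop-1-ynyllithium | [Li]C#CC | intermediate (not isolated)
20 | lithium prop-1-ynolate | CC#CO[Li] | intermediate (not isolated)
21 | 1-(triisopropylsiloxy)prop-1-yne | CC#CO[Si](C(C)C)(C(C)C)C(C)C | intermediate
22 | 2-{[2,4-bis(benzyloxy)-6-methoxy-5-methyl-3-propanoylphenyl]methyl}-3-(triisopropylsiloxy)buta-1,3-dien-1-one (vinylketene) | O=C=C(Cc1c(OCc2ccccc2)c(C(=O)CC)c(OCc2ccccc2)c(C)c1OC)C(=C)O[Si](C(C)C)(C(C)C)C(C)C | intermediate (not isolated)
23 | 4-{[2,4-bis(benzyloxy)-6-methoxy-5-methyl-3-propanoylphenyl]methyl}-2-methyl-3-(triisopropylsiloxy)-4-[1-(triisopropylsiloxy)ethenyl]cyclobut-2-en-1-one (racemic, transient) | O=C1C(C)=C(O[Si](C(C)C)(C(C)C)C(C)C)C1(Cc2c(OCc3ccccc3)c(C(=O)CC)c(OCc3ccccc3)c(C)c2OC)C(=C)O[Si](C(C)C)(C(C)C)C(C)C | intermediate (not isolated)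
24 | (3E)-4-{[2,4-bis(benzyloxy)-6-methoxy-5-methyl-3-propanoylphenyl]methyl}-2-methyl-3,5-bis(triisopropylsiloxy)hexa-1,3,5-trien-1-one (ketenyl and siloxyvinyl groups cis on the central double bond) | O=C=C(C)/C(O[Si](C(C)C)(C(C)C)C(C)C)=C(\C(=C)O[Si](C(C)C)(C(C)C)C(C)C)Cc1c(OCc2ccccc2)c(C(=O)CC)c(OCc2ccccc2)c(C)c1OC | intermediate (not isolated)
25 | 4-{[2,4-bis(benzyloxy)-6-methoxy-5-methyl-3-propanoylphenyl]methyl}-2-methyl-3,5-bis(triisopropylsiloxy)cyclohexa-2,4-dien-1-one | O=C1CC(O[Si](C(C)C)(C(C)C)C(C)C)=C(Cc2c(OCc3ccccc3)c(C(=O)CC)c(OCc3ccccc3)c(C)c2OC)C(O[Si](C(C)C)(C(C)C)C(C)C)=C1C | intermediate (not isolated)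
26 | 1-[2,6-bis(benzyloxy)-3-{[4-hydroxy-3-methyl-2,6-bis(triisopropylsiloxy)phenyl]methyl}-4-methoxy-5-methylphenyl]propan-1-one | CC(C)[Si](C(C)C)(C(C)C)Oc1cc(O)c(C)c(O[Si](C(C)C)(C(C)C)C(C)C)c1Cc1c(OCc2ccccc2)c(C(=O)CC)c(OCc2ccccc2)c(C)c1OC | intermediate (product of the key step)
27 | butanoyl chloride | CCCC(=O)Cl | starting material
28 | 1-[5-{[2,4-bis(benzyloxy)-6-methoxy-5-methyl-3-propanoylphenyl]methyl}-2-hydroxy-3-methyl-4,6-bis(triisopropylsiloxy)phenyl]butan-1-one | CCCC(=O)c1c(O)c(C)c(O[Si](C(C)C)(C(C)C)C(C)C)c(Cc2c(OCc3ccccc3)c(C(=O)CC)c(OCc3ccccc3)c(C)c2OC)c1O[Si](C(C)C)(C(C)C)C(C)C | intermediate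
29 | 1-[3-{[2,4-bis(benzyloxy)-6-methoxy-5-methyl-3-propanoylphenyl]methyl}-2,4,6-trihydroxy-5-methylphenyl]butan-1-one | CCCC(=O)c1c(O)c(C)c(O)c(Cc2c(OCc3ccccc3)c(C(=O)CC)c(OCc3ccccc3)c(C)c2OC)c1O | intermediate
30 | 1-[3-[(2,4-dihydroxy-6-methoxy-5-methyl-3-propanoylphenyl)methyl]-2,4,6-trihydroxy-5-methylphenyl]butan-1-one | CCCC(=O)c1c(O)c(C)c(O)c(Cc2c(O)c(C(=O)CC)c(O)c(C)c2OC)c1O | target

Total step count: 15. Longest linear sequence: 14 steps (steps 1 to 10, then 12 to 15); step 11 is a one-step side branch.

Steps most likely to fail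

1. Step 12. The vinylketene may be consumed by dimerisation or by acylating the product phenol. The [2+2] addition may also be slowed by crowding, because the bridge carbon ends between two bulky siloxy groups and faces two ortho substituents of ring B. The fallback gives up the annulation and makes the bridge bond by electrophilic benzylation. It sets out from 7 and comes back at 29. Friedel–Crafts acylation of 1 with 27 (AlCl3, PhNO2–CH2Cl2) should give 1-(2,4,6-trihydroxy-3-methylphenyl)butan-1-one F1. Its single free ring carbon should then be alkylated by the benzylic cation from alcohol 7 (TsOH cat., dioxane, rt) to give 29 directly, and step 15 follows.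

2. Step 13. The Lewis acid may strip or transfer benzyl groups from the chelating oxygens of ring B, attack at the crowded ring A carbon 1 may be slow, and O-acylation may compete. The fallback avoids strong Lewis acids by building the ketone in three known operations. It sets out from 26 and comes back at 28. Magnesium-mediated ortho-formylation (MgCl2, Et3N, paraformaldehyde, MeCN, reflux) should give 3-{[2,4-bis(benzyloxy)-6-methoxy-5-methyl-3-propanoylphenyl]methyl}-6-hydroxy-5-methyl-2,4-bis(triisopropylsiloxy)benzaldehyde F2. Grignard addition of n-PrMgBr (3 equiv, THF, −78 °C; the shielded ring B ketone should not add) should give the racemic benzylic alcohol 1-[2,6-bis(benzyloxy)-3-{[4-hydroxy-5-(1-hydroxybutyl)-3-methyl-2,6-bis(triisopropylsiloxy)phenyl]methyl}-4-methoxy-5-methylphenyl]propan-1-one F3. Oxidation with MnO2 (CH2Cl2, rt) then returns 28.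

3. Step 8. Ketene may dimerise faster than it adds to the substituted ynol ether, and traces of acid may hydrate the ynol ether. The fallback uses the more electrophilic dichloroketene and then removes the chlorines. It sets out from 12 and comes back at 15. Cycloaddition with dichloroketene (Cl3CCOCl, Zn–Cu couple, Et2O, rt) should give 4,4-dichloro-3-ethoxy-2-{[2,4-bis(benzyloxy)-6-methoxy-5-methyl-3-propanoylphenyl]methyl}cyclobut-2-en-1-one F4. Reductive dechlorination with zinc dust (AcOH–TMEDA, EtOH, 0 °C) then gives 15.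

Further compounds
F1 | step 12 | 1-(2,4,6-trihydroxy-3-methylphenyl)butan-1-one | CCCC(=O)c1c(O)cc(O)c(C)c1O
F2 | step 13 | 3-{[2,4-bis(benzyloxy)-6-methoxy-5-methyl-3-propanoylphenyl]methyl}-6-hydroxy-5-methyl-2,4-bis(triisopropylsiloxy)benzaldehyde | O=Cc1c(O)c(C)c(O[Si](C(C)C)(C(C)C)C(C)C)c(Cc2c(OCc3ccccc3)c(C(=O)CC)c(OCc3ccccc3)c(C)c2OC)c1O[Si](C(C)C)(C(C)C)C(C)C
F3 | step 13 | 1-[2,6-bis(benzyloxy)-3-{[4-hydroxy-5-(1-hydroxybutyl)-3-methyl-2,6-bis(triisopropylsiloxy)phenyl]methyl}-4-methoxy-5-methylphenyl]propan-1-one (racemic) | CCCC(O)c1c(O)c(C)c(O[Si](C(C)C)(C(C)C)C(C)C)c(Cc2c(OCc3ccccc3)c(C(=O)CC)c(OCc3ccccc3)c(C)c2OC)c1O[Si](C(C)C)(C(C)C)C(C)C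
F4 | step 8 | 4,4-dichloro-3-ethoxy-2-{[2,4-bis(benzyloxy)-6-methoxy-5-methyl-3-propanoylphenyl]methyl}cyclobut-2-en-1-one | CCOC1=C(Cc2c(OCc3ccccc3)c(C(=O)CC)c(OCc3ccccc3)c(C)c2OC)C(=O)C1(Cl)Cl
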